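**Retrosynthetic overview**
1. The route rests on the C1–C2 bond, which joins the benzylic CH2 (C1) on the 1,3,5-trisubstituted benzene ring to the acetoxy-bearing stereocentre C2 of the tridecane chain. No ring is formed at any stage; the benzene ring is bought.
2. C2–OAc ⇒ C2–OH ⇒ C2–B. C1–C2 is cut so that C2 is a sparteine-bound α-carbamoyloxy carbanion that then acts as a carbenoid (C2–C13 carbamate 11), and C1 is the migrating group of benzylic pinacol boronate 17.
3. Carbamate 11: the C8 stereocentre comes from (R)-epichlorohydrin through two copper-catalysed Grignard openings (pent-4-enyl, then butyl), followed by silylation, hydroboration and carbamoylation.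
4. Boronate 17: 3-hydroxy-5-methoxybenzaldehyde is silylated, reduced, chlorinated and borylated.
5. After the coupling C2–OH is the only free hydroxyl: acetylation, then buffered fluoride frees C8–OH and the phenol.

Key step: step 11

Remark: the chain is numbered from the benzylic CH2 (C1) to C13; C8–OH is carried as a TBS ether and the phenol as a TIPS ether, so that one buffered fluoride treatment frees both beside the acetate while the aryl silyl ether survives the basic steps.

**Route**

Step 1
Reactants: 1 (R)-epichlorohydrin; 2 5-bromo-1-pentene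
Product: 4 (R)-1-chlorooct-7-en-2-ol, via pent-4-enylmagnesium bromide 3 (not isolated)
Conditions: 2, Mg, THF, rt; then 1, CuI (5 mol%), THF, −40 → −20 °C; aq NH4Cl
Reagents that add atoms: none
Why: The copper-catalysed Grignard reagent should open the epoxide by SN2 attack at its unsubstituted CH2 faster than it displaces chloride, so the stereocentre of 1 (the later C8) is carried into 4 without any bond to it being broken.

Step 2
Reactants: 4 (R)-1-chlorooct-7-en-2-ol
Product: 5 (R)-2-(hex-5-en-1-yl)oxirane
Conditions: powdered NaOH, Et2O, rt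
Reagents that add atoms: none
Why: Intramolecular Williamson etherification of the chlorohydrin alkoxide at the CH2Cl carbon closes the epoxide without touching the stereocentre.

Step 3
Reactants: 5 (R)-2-(hex-5-en-1-yl)oxirane; 6 n-butylmagnesium chloride
Product: 7 (S)-dodec-11-en-6-ol
Conditions: 6 (2 M in THF), CuI (10 mol%), THF, −40 → −20 °C; aq NH4Cl
Reagents that add atoms: none
Why: Copper-catalysed SN2 opening at the terminal epoxide carbon completes the pentyl arm with the C–O stereocentre untouched; the descriptor changes from R to S only because the CIP ranking of the two arms changes.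

Step 4
Reactants: 7 (S)-dodec-11-en-6-ol
Product: 8 tert-butyl{[(6S)-dodec-11-en-6-yl]oxy}dimethylsilane
Conditions: TBSCl, imidazole, DMF, rt
Reagents that add atoms: tert-butyldimethylsilyl chloride, CC(C)(C)[Si](C)(C)Cl
Why: Imidazole-promoted silylation of the secondary alcohol gives a TBS ether that is inert to the later borane, base and organolithium steps.

Step 5
Reactants: 8 tert-butyl{[(6S)-dodec-11-en-6-yl]oxy}dimethylsilane
Product: 10 (7S)-7-[(tert-butyldimethylsilyl)oxy]dodecan-1-ol, via alkyl-9-BBN adduct 9 (not isolated)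
Conditions: 9-BBN, THF, 0 °C → rt; then NaOH, H2O2, H2O, 0 °C → rt
Reagents that add atoms: hydrogen peroxide, OO
Why: Hydroboration–oxidation with the bulky borane places boron, and then oxygen, on the terminal carbon of the monosubstituted alkene (anti-Markovnikov).

Step 6
Reactants: 10 (7S)-7-[(tert-butyldimethylsilyl)oxy]dodecan-1-ol
Product: 11 (7S)-7-[(tert-butyldimethylsilyl)oxy]dodecyl N,N-diisopropylcarbamate
Conditions: iPr2NCOCl, Et3N, CH2Cl2, reflux
Reagents that add atoms: N,N-diisopropylcarbamoyl chloride, CC(C)N(C(C)C)C(Cl)=O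
Why: O-carbamoylation of the primary alcohol installs the hindered carbamate that later directs the lithiation and serves as leaving group.

Step 7
Reactants: 12 3-hydroxy-5-methoxybenzaldehyde
Product: 13 3-methoxy-5-(triisopropylsilyloxy)benzaldehyde
Conditions: TIPSCl, imidazole, DMF, rt
Reagents that add atoms: triisopropylsilyl chloride, CC(C)[Si](Cl)(C(C)C)C(C)C
Why: Silylation of the phenol is fast and leaves the aldehyde untouched; the bulky TIPS group gives the most base-stable aryl silyl ether.

Step 8
Reactants: 13 3-methoxy-5-(triisopropylsilyloxy)benzaldehyde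
Product: 14 [3-methoxy-5-(triisopropylsilyloxy)phenyl]methanol
Conditions: NaBH4, THF/MeOH, 0 °C
Reagents that add atoms: none
Why: Borohydride reduction of the aryl aldehyde gives the benzylic alcohol under conditions that the aryl silyl ether tolerates.

Step 9
Reactants: 14 [3-methoxy-5-(triisopropylsilyloxy)phenyl]methanol
Product: 15 [3-(chloromethyl)-5-methoxyphenoxy]triisopropylsilane
Conditions: SOCl2, pyridine, CH2Cl2, 0 °C → rt
Reagents that add atoms: thionyl chloride, ClS(Cl)=O
Why: Deoxychlorination through the chlorosulfite converts the benzylic alcohol into the chloride, with pyridine taking up HCl so that the silyl ether is not exposed to acid.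

Step 10
Reactants: 15 [3-(chloromethyl)-5-methoxyphenoxy]triisopropylsilane; 16 bis(pinacolato)diboron
Product: 17 2-[3-methoxy-5-(triisopropylsilyloxy)benzyl]-4,4,5,5-tetramethyl-1,3,2-dioxaborolane
Conditions: Pd(dba)2 (3 mol%), P(4-MeOC6H4)3 (6 mol%), KOAc, toluene, 50 °C
Reagents that add atoms: none
Why: Miyaura borylation of a benzylic chloride: oxidative addition of the C–Cl bond to zerovalent palladium, acetate-assisted transmetalation with 16 and reductive elimination give the benzylic pinacol boronate.

Step 11
Reactants: 11 (7S)-7-[(tert-butyldimethylsilyl)oxy]dodecyl N,N-diisopropylcarbamate; 17 2-[3-methoxy-5-(triisopropylsilyloxy)benzyl]-4,4,5,5-tetramethyl-1,3,2-dioxaborolane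
Product: 21 (2R,8S)-8-[(tert-butyldimethylsilyl)oxy]-1-[3-methoxy-5-(triisopropylsilyloxy)phenyl]tridecan-2-ol, via lithiated carbamate 18 (not isolated), via boron ate complex 19 (not isolated), via secondary boronic ester 20 (not isolated)
Conditions: 11, (−)-sparteine, s-BuLi, Et2O, −78 °C, 5 h; 17, −78 °C, 1 h; MgBr2·OEt2, −78 °C → reflux, 16 h; then NaBO3·4H2O, THF/H2O, rt
Reagents that add atoms: sodium perborate tetrahydrate, O[B-]1(O)OO[B-](O)(O)OO1.[Na+].[Na+]
Why: s-BuLi bound to (−)-sparteine and directed by the carbamate carbonyl removes the pro-S hydrogen at C2 of 11 to give the configurationally stable (S)-organolithium 18, which adds to the empty orbital on boron of 17 with retention to give ate complex 19. On warming with MgBr2·OEt2 the benzyl group shifts from boron to C2 anti to the departing carbamate (inversion at C2), forming the C1–C2 bond in boronic ester 20, and perborate then replaces boron by oxygen with retention. The closest known reaction type is the lithiation–borylation of sparteine-complexed primary alkyl carbamates with pinacol boronic esters followed by oxidation, a 1,2-metallate rearrangement related to the Matteson homologation; no ring is closed. The new stereocentre C2 is set by the reagent alone: (−)-sparteine gives the S organolithium, and retention, inversion, retention lead to 2R, independent of the remote C8 centre. The step needs selection of one diastereotopic C2–H and carbon-over-oxygen migration at boron; the first is secured by the carbamate–sparteine–lithium complex, the second by the high migratory aptitude of benzyl and the magnesium Lewis acid, while the silyl ethers offer no acidic site and perborate is mild enough for the aryl silyl ether.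

Step 12
Reactants: 21 (2R,8S)-8-[(tert-butyldimethylsilyl)oxy]-1-[3-methoxy-5-(triisopropylsilyloxy)phenyl]tridecan-2-ol
Product: 22 (2R,8S)-8-[(tert-butyldimethylsilyl)oxy]-1-[3-methoxy-5-(triisopropylsilyloxy)phenyl]tridecan-2-yl acetate
Conditions: Ac2O, pyridine, DMAP (cat.), CH2Cl2, rt
Reagents that add atoms: acetic anhydride, CC(=O)OC(C)=O
Why: DMAP-catalysed acylation of the only free hydroxyl (C2) proceeds with retention because the C–O bond is not broken.

Step 13
Reactants: 22 (2R,8S)-8-[(tert-butyldimethylsilyl)oxy]-1-[3-methoxy-5-(triisopropylsilyloxy)phenyl]tridecan-2-yl acetate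
Product: 23 (2R,8S)-8-hydroxy-1-(3-hydroxy-5-methoxyphenyl)tridecan-2-yl acetate
Conditions: Bu4NF, AcOH (1:1), THF, 0 °C → rt
Reagents that add atoms: none
Why: Fluoride cleaves both Si–O bonds, while acetic acid keeps the medium non-basic so that the secondary acetate should neither hydrolyse nor be transferred to the liberated phenoxide.

**Compound list**
1 | (R)-epichlorohydrin, (R)-2-(chloromethyl)oxirane | ClC[C@H]1CO1 | starting material
2 | 5-bromo-1-pentene | C=CCCCBr | starting material
3 | pent-4-enylmagnesium bromide | C=CCCC[Mg]Br | intermediate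
4 | (R)-1-chlorooct-7-en-2-ol | ClC[C@H](O)CCCCC=C | intermediate
5 | (R)-2-(hex-5-en-1-yl)oxirane | C=CCCCC[C@@H]1CO1 | intermediate
6 | n-butylmagnesium chloride | CCCC[Mg]Cl | starting material
7 | (S)-dodec-11-en-6-ol | CCCCC[C@H](O)CCCCC=C | intermediate
8 | tert-butyl{[(6S)-dodec-11-en-6-yl]oxy}dimethylsilane | CCCCC[C@H](O[Si](C)(C)C(C)(C)C)CCCCC=C | intermediate
9 | 9-{(7S)-7-[(tert-butyldimethylsilyl)oxy]dodecyl}-9-borabicyclo[3.3.1]nonane | CCCCC[C@H](O[Si](C)(C)C(C)(C)C)CCCCCCB1C2CCCC1CCC2 | intermediate
10 | (7S)-7-[(tert-butyldimethylsilyl)oxy]dodecan-1-ol | CCCCC[C@H](O[Si](C)(C)C(C)(C)C)CCCCCCO | intermediate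
11 | (7S)-7-[(tert-butyldimethylsilyl)oxy]dodecyl N,N-diisopropylcarbamate | CCCCC[C@H](O[Si](C)(C)C(C)(C)C)CCCCCCOC(=O)N(C(C)C)C(C)C | intermediate
12 | 3-hydroxy-5-methoxybenzaldehyde | COc1cc(O)cc(C=O)c1 | starting material
13 | 3-methoxy-5-(triisopropylsilyloxy)benzaldehyde | COc1cc(C=O)cc(O[Si](C(C)C)(C(C)C)C(C)C)c1 | intermediate
14 | [3-methoxy-5-(triisopropylsilyloxy)phenyl]methanol | COc1cc(CO)cc(O[Si](C(C)C)(C(C)C)C(C)C)c1 | intermediate
15 | [3-(chloromethyl)-5-methoxyphenoxy]triisopropylsilane | COc1cc(CCl)cc(O[Si](C(C)C)(C(C)C)C(C)C)c1 | intermediate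
16 | bis(pinacolato)diboron | CC1(C)OB(OC1(C)C)B1OC(C)(C)C(C)(C)O1 | starting material
17 | 2-[3-methoxy-5-(triisopropylsilyloxy)benzyl]-4,4,5,5-tetramethyl-1,3,2-dioxaborolane | COc1cc(CB2OC(C)(C)C(C)(C)O2)cc(O[Si](C(C)C)(C(C)C)C(C)C)c1 | intermediate
18 | {(1S,7S)-7-[(tert-butyldimethylsilyl)oxy]-1-[(diisopropylcarbamoyl)oxy]dodecyl}lithium, (−)-sparteine complex | CCCCC[C@H](O[Si](C)(C)C(C)(C)C)CCCCC[C@H]([Li])OC(=O)N(C(C)C)C(C)C | intermediate
19 | lithium {(1S,7S)-7-[(tert-butyldimethylsilyl)oxy]-1-[(diisopropylcarbamoyl)oxy]dodecyl}[3-methoxy-5-(triisopropylsilyloxy)benzyl](pinacolato)borate | CCCCC[C@H](O[Si](C)(C)C(C)(C)C)CCCCC[C@@H](OC(=O)N(C(C)C)C(C)C)[B-]1(Cc2cc(OC)cc(O[Si](C(C)C)(C(C)C)C(C)C)c2)OC(C)(C)C(C)(C)O1.[Li+] | intermediate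
20 | 2-{(2R,8S)-8-[(tert-butyldimethylsilyl)oxy]-1-[3-methoxy-5-(triisopropylsilyloxy)phenyl]tridecan-2-yl}-4,4,5,5-tetramethyl-1,3,2-dioxaborolane | CCCCC[C@H](O[Si](C)(C)C(C)(C)C)CCCCC[C@H](Cc1cc(OC)cc(O[Si](C(C)C)(C(C)C)C(C)C)c1)B1OC(C)(C)C(C)(C)O1 | intermediate
21 | (2R,8S)-8-[(tert-butyldimethylsilyl)oxy]-1-[3-methoxy-5-(triisopropylsilyloxy)phenyl]tridecan-2-ol | CCCCC[C@H](O[Si](C)(C)C(C)(C)C)CCCCC[C@H](Cc1cc(OC)cc(O[Si](C(C)C)(C(C)C)C(C)C)c1)O | intermediate
22 | (2R,8S)-8-[(tert-butyldimethylsilyl)oxy]-1-[3-methoxy-5-(triisopropylsilyloxy)phenyl]tridecan-2-yl acetate | CCCCC[C@H](O[Si](C)(C)C(C)(C)C)CCCCC[C@H](Cc1cc(OC)cc(O[Si](C(C)C)(C(C)C)C(C)C)c1)OC(C)=O | intermediate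
23 | (2R,8S)-8-hydroxy-1-(3-hydroxy-5-methoxyphenyl)tridecan-2-yl acetate | CCCCC[C@H](O)CCCCC[C@H](Cc1cc(O)cc(OC)c1)OC(C)=O | target

**Step count**
Total steps: 13. Longest linear sequence: 9 steps (steps 1–6 and 11–13, from (R)-epichlorohydrin); the arene branch is 4 steps (7–10) before the coupling.

**Steps most likely to fail**

Step 11. The selection between the two diastereotopic C2 hydrogens may be incomplete if part of the organolithium is not sparteine-bound, and the resulting C2 epimer would be hard to separate because C2 and C8 are remote. The lithiated carbamate may also deprotonate the acidic benzylic CH2 of the boronate instead of adding to boron, and the 1,2-shift of a pinacol ate complex may be sluggish. The fallback sets out from alcohol 10 and returns at alcohol 21; it forms the aryl–C1 bond in place of C1–C2 and sets C2 by catalyst-controlled resolution. Dess–Martin oxidation of 10 should give (7S)-7-[(tert-butyldimethylsilyl)oxy]dodecanal F1. Corey–Chaykovsky methylenation (Me3SI, KN(SiMe3)2, THF) turns it into the terminal epoxide tert-butyldimethyl{[(6S)-11-(oxiran-2-yl)undecan-6-yl]oxy}silane F2 as a mixture of C2 epimers. Hydrolytic kinetic resolution with (R,R)-N,N′-bis(3,5-di-tert-butylsalicylidene)-1,2-cyclohexanediaminocobalt acetate (trivalent cobalt, 0.55 equiv H2O) should leave the (2R)-epoxide tert-butyldimethyl({(6S)-11-[(2R)-oxiran-2-yl]undecan-6-yl}oxy)silane F3. Bought 3-bromo-5-methoxyphenol is silylated (TIPSCl, imidazole) to 1-bromo-3-methoxy-5-(triisopropylsilyloxy)benzene F4 and converted with Mg in THF into [3-methoxy-5-(triisopropylsilyloxy)phenyl]magnesium bromide F5. F5 opens F3 at its CH2 under CuI catalysis to give 21.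

Step 10. Reductive homocoupling of the benzylic chloride to the bibenzyl may compete with borylation, and the benzylic boronate may lose boron on silica. The fallback sets out from chloride 15 and returns at boronate 17; it reverses the polarity, using a nucleophilic benzyl and an electrophilic boron reagent without palladium. Slow addition of 15 to Mg in Et2O at 0 °C gives [3-methoxy-5-(triisopropylsilyloxy)benzyl]magnesium chloride F6, which is quenched at −78 °C with 2-isopropoxy-4,4,5,5-tetramethyl-1,3,2-dioxaborolane to give 17 after aqueous work-up.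

Step 13. Cleavage of the secondary alkyl silyl ether may be slow under buffered fluoride, and long exposure may lead to loss of the acetate or its transfer to the phenoxide. The fallback sets out from acetate 22 and returns at target 23; it replaces the single fluoride treatment by two cleavages of different mechanism. Acid-catalysed methanolysis (camphorsulfonic acid, MeOH/CH2Cl2, 0 °C → rt) removes only the alkyl TBS group to give (2R,8S)-8-hydroxy-1-[3-methoxy-5-(triisopropylsilyloxy)phenyl]tridecan-2-yl acetate F7. The aryl TIPS ether of F7 is then cleaved within minutes by Bu4NF/AcOH in THF at 0 °C to give 23.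

**Further compounds**
F1 | step 11 | (7S)-7-[(tert-butyldimethylsilyl)oxy]dodecanal | CCCCC[C@H](O[Si](C)(C)C(C)(C)C)CCCCCC=O
F2 | step 11 | tert-butyldimethyl{[(6S)-11-(oxiran-2-yl)undecan-6-yl]oxy}silane, mixture of epimers at the oxirane carbon | CCCCC[C@H](O[Si](C)(C)C(C)(C)C)CCCCCC1CO1
F3 | step 11 | tert-butyldimethyl({(6S)-11-[(2R)-oxiran-2-yl]undecan-6-yl}oxy)silane | CCCCC[C@H](O[Si](C)(C)C(C)(C)C)CCCCC[C@@H]1CO1
F4 | step 11 | 1-bromo-3-methoxy-5-(triisopropylsilyloxy)benzene | COc1cc(Br)cc(O[Si](C(C)C)(C(C)C)C(C)C)c1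
F5 | step 11 | [3-methoxy-5-(triisopropylsilyloxy)phenyl]magnesium bromide | COc1cc([Mg]Br)cc(O[Si](C(C)C)(C(C)C)C(C)C)c1
F6 | step 10 | [3-methoxy-5-(triisopropylsilyloxy)benzyl]magnesium chloride | COc1cc(C[Mg]Cl)cc(O[Si](C(C)C)(C(C)C)C(C)C)c1
F7 | step 13 | (2R,8S)-8-hydroxy-1-[3-methoxy-5-(triisopropylsilyloxy)phenyl]tridecan-2-yl acetate | CCCCC[C@H](O)CCCCC[C@H](Cc1cc(OC)cc(O[Si](C(C)C)(C(C)C)C(C)C)c1)OC(C)=O
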